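**Retrosynthetic overview**

1. The quinone ring is numbered C1(=O), C2 (side chain), C3 (Me), C4(=O), C5 (Me), C6 (Me). The enabling feature: the side-chain carbinol oxygen lies five bonds from C1 (O–C3'–C2'–C1'–C2–C1), so O and C1 can be joined in a temporary six-membered oxygen ring (the chroman ring of α-tocopherol, hydroquinone oxidation level). The last event is oxidative opening of that ring (C1–O cleaved, C1=O formed).
2. Key disconnection, an intramolecular Dötz benzannulation: C1–C2 (carbene carbon to the tethered alkyne carbon), C3–C4 (alkyne carbon to CO) and C4–C5 (CO to butenyl β-carbon). C1 and C4 both come from Cr(CO)6, C5/C6 from a but-2-en-2-yl group, C2/C3 from a 2-alkyne. The precursor is alkoxycarbene complex 14, whose alkoxy group is alkynol 7.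
3. Alkynol 7: the C1'–alkyne bond comes from opening oxetane 5 with 1-propynyllithium; 5 comes from diol 3. The carbinol stereocenter is set by Sharpless epoxidation of natural phytol 1, which already carries the two methyl-branched stereocenters.
4. Ring order: oxirane (step 1, opened in step 2), oxetane (step 3, opened in step 4), then in step 7 the dihydropyran ring, the carbocycle, and re-opening of the dihydropyran ring.

Key step: step 7

Assumption: natural phytol is used as the commercial (2E,7R,11R) isomer, and 2-bromobut-2-ene as the commercial E/Z mixture, whose alkene geometry is erased in step 7.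

**Route**

Step 1
Reactants: 1 natural phytol, (2E,7R,11R)-3,7,11,15-tetramethylhexadec-2-en-1-ol
Product: 2 [(2R,3R)-3-methyl-3-[(4R,8R)-4,8,12-trimethyltridecyl]oxiran-2-yl]methanol
Conditions: Ti(OiPr)4 (cat.), D-(−)-diethyl tartrate (cat.), t-BuOOH, 4 Å molecular sieves, CH2Cl2, −20 °C
Reagents that add atoms: tert-butyl hydroperoxide, CC(C)(C)OO
Why: Sharpless asymmetric epoxidation of an (E)-trisubstituted allylic alcohol, in which the D-(−)-tartrate titanium catalyst should deliver oxygen to the alkene face that gives the (2R,3R)-epoxide (the mirror image of the outcome with the L-(+)-ligand), fixing the later carbinol carbon as R by reagent control.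

Step 2
Reactants: 2 (2R,3R)-epoxy alcohol
Product: 3 (3R,7R,11R)-3,7,11,15-tetramethylhexadecane-1,3-diol
Conditions: NaAlH2(OCH2CH2OMe)2, THF, 0 °C to rt; then aqueous work-up
Reagents that add atoms: none
Why: Hydroxyl-directed hydride opening of a 2,3-epoxy alcohol at C2 is the known route to 1,3-diols with this aluminate, and the C3–O bond is not touched, so C3 stays R.

Step 3
Reactants: 3 (3R,7R,11R)-1,3-diol
Product: 5 (2R)-2-methyl-2-[(4R,8R)-4,8,12-trimethyltridecyl]oxetane, via monotosylate 4 (not isolated)
Conditions: n-BuLi (1 equiv), THF, 0 °C; TsCl (1 equiv); then n-BuLi (1 equiv), 0 to 60 °C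
Reagents that add atoms: none
Why: One-pot oxetane synthesis from a 1,3-diol by selective sulfonylation of the primary alkoxide and intramolecular Williamson displacement (4-exo-tet) by the tertiary alkoxide, helped by the Thorpe–Ingold effect; substitution occurs only at the CH2 carbon, so the quaternary stereocenter is retained.

Step 4
Reactants: 5 (2R)-oxetane; 6 1-propynyllithium (MeC≡CLi)
Product: 7 (6R,10R,14R)-6,10,14,18-tetramethylnonadec-2-yn-6-ol
Conditions: BF3·OEt2, THF, −78 °C; then aqueous work-up
Reagents that add atoms: none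
Why: BF3-promoted SN2 opening of an oxetane by a lithium acetylide at the unsubstituted CH2–O carbon is a known reaction type and leaves the quaternary C–O bond and its configuration intact.

Step 5
Reactants: 8 2-bromobut-2-ene (E/Z mixture); 9 Cr(CO)6
Product: 12 Me4N[(CO)5Cr=C(O)C(Me)=CHMe] (tetramethylammonium pentacarbonyl(2-methylbut-2-enoyl)chromate), via MeCH=C(Me)Li 10 (not isolated), via Li[(CO)5Cr=C(O)C(Me)=CHMe] 11 (not isolated)
Conditions: t-BuLi (2 equiv), Et2O, −78 °C; Cr(CO)6, Et2O, 0 °C to rt; then Me4NBr, H2O
Reagents that add atoms: tetramethylammonium bromide, C[N+](C)(C)C.[Br-]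
Why: Halogen–lithium exchange, addition of the vinyllithium to a CO ligand (Fischer acylmetalate synthesis) and cation exchange to the storable ammonium salt are standard for this butenyl unit, and the alkene geometry need not be controlled because the butenyl β-carbon becomes an aromatic carbon in step 7.

Step 6
Reactants: 12 tetramethylammonium acylchromate; 7 alkynol
Product: 14 pentacarbonyl{(but-2-en-2-yl)[(6R,10R,14R)-6,10,14,18-tetramethylnonadec-2-yn-6-yloxy]carbene}chromium, via (CO)5Cr=C(OCOtBu)C(Me)=CHMe 13 (not isolated)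
Conditions: t-BuCOCl, CH2Cl2, −40 °C; then 7, −40 to 0 °C
Reagents that add atoms: none
Why: Proposed new method: O-acylation of 12 should give the strongly electrophilic acyloxycarbene 13, whose carbene carbon is expected to undergo addition–elimination by the tertiary hydroxyl of 7 (attack at the pivaloyl carbonyl is blocked by the tert-butyl group) with loss of pivalic acid and without touching the carbinol C–O bond, so the configuration is retained; the closest known reaction type is the alcoholysis of acyloxycarbene chromium complexes by primary and hindered secondary alcohols, extended here to a tertiary alcohol.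

Step 7
Reactants: 14 tethered alkoxycarbene complex
Product: 17 2-[(3R,7R,11R)-3-hydroxy-3,7,11,15-tetramethylhexadecyl]-3,5,6-trimethylcyclohexa-2,5-diene-1,4-dione, via α-tocopherol 15 (not isolated), via 8a-hydroxy-α-tocopherone 16 (not isolated)
Conditions: THF (0.01 M), 55 °C, Ar; then (NH4)2Ce(NO3)6, MeCN/H2O, 0 °C
Reagents that add atoms: water, O
Why: Thermal loss of one CO from 14 should be followed by insertion of the tethered alkyne into the Cr=C bond (carbene carbon to the tether-bearing alkyne carbon, quinone C1–C2), CO insertion at the other alkyne carbon (C3–C4) and 6π-electrocyclization of the resulting dienylketene onto the butenyl β-carbon (C4–C5), and tautomerization then gives α-tocopherol 15 (partly as its Cr(CO)3 complex) with all six ring substituents in place. The closest known reaction type is the intramolecular Dötz benzannulation of alkenyl(alkynyloxy)carbene chromium complexes with oxidative work-up. The oxygen ring is closed in the exo mode of the carbene–alkyne insertion (six-membered, with the oxygen and the former carbene carbon inside and the new carbene carbon outside), and the carbocycle is closed by the 6π-electrocyclization. No new stereocenter remains, because the quaternary carbon keeps its C–O bond throughout and the hemiketal carbon of 16 becomes a carbonyl carbon again. The step needs regioselective alkyne insertion, which the two-methylene tether secures because only the six-membered mode is geometrically accessible, and CO insertion in preference to cyclopentannulation, which the alkoxy donor on chromium and the alkenyl carbene substituent favour, while both butenyl geometries converge. (NH4)2Ce(NO3)6 then removes two electrons from 15, water adds to the aryl carbon that bears the ring oxygen to give hemiketal 16, and its collapse opens the temporary ring to the para-quinone and the free tertiary alcohol, the para-hydroxyl fixing the quinone pattern.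

**Compound list**

1 | natural phytol, (2E,7R,11R)-3,7,11,15-tetramethylhexadec-2-en-1-ol | OC/C=C(\C)CCC[C@H](C)CCC[C@H](C)CCCC(C)C | starting material
2 | [(2R,3R)-3-methyl-3-[(4R,8R)-4,8,12-trimethyltridecyl]oxiran-2-yl]methanol | OC[C@H]1O[C@]1(C)CCC[C@H](C)CCC[C@H](C)CCCC(C)C | intermediate
3 | (3R,7R,11R)-3,7,11,15-tetramethylhexadecane-1,3-diol | OCC[C@](C)(O)CCC[C@H](C)CCC[C@H](C)CCCC(C)C | intermediate
4 | (3R,7R,11R)-3-hydroxy-3,7,11,15-tetramethylhexadecyl 4-methylbenzenesulfonate | Cc1ccc(cc1)S(=O)(=O)OCC[C@](C)(O)CCC[C@H](C)CCC[C@H](C)CCCC(C)C | intermediate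
5 | (2R)-2-methyl-2-[(4R,8R)-4,8,12-trimethyltridecyl]oxetane | O1CC[C@@]1(C)CCC[C@H](C)CCC[C@H](C)CCCC(C)C | intermediate
6 | 1-propynyllithium, MeC≡CLi | [Li]C#CC | starting material
7 | (6R,10R,14R)-6,10,14,18-tetramethylnonadec-2-yn-6-ol | CC#CCC[C@](C)(O)CCC[C@H](C)CCC[C@H](C)CCCC(C)C | intermediate
8 | 2-bromobut-2-ene (E/Z mixture) | CC=C(C)Br | starting material
9 | Cr(CO)6, hexacarbonylchromium | O=C=[Cr](=C=O)(=C=O)(=C=O)(=C=O)=C=O | starting material
10 | but-2-en-2-yllithium, MeCH=C(Me)Li (E/Z mixture) | [Li]C(C)=CC | intermediate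
11 | Li[(CO)5Cr=C(O)C(Me)=CHMe], lithium pentacarbonyl(2-methylbut-2-enoyl)chromate | [Li+].[O-]C(C(C)=CC)=[Cr](=C=O)(=C=O)(=C=O)(=C=O)=C=O | intermediate
12 | Me4N[(CO)5Cr=C(O)C(Me)=CHMe], tetramethylammonium pentacarbonyl(2-methylbut-2-enoyl)chromate | C[N+](C)(C)C.[O-]C(C(C)=CC)=[Cr](=C=O)(=C=O)(=C=O)(=C=O)=C=O | intermediate
13 | (CO)5Cr=C(OCOtBu)C(Me)=CHMe, pentacarbonyl[(but-2-en-2-yl)(pivaloyloxy)carbene]chromium | CC(C)(C)C(=O)OC(C(C)=CC)=[Cr](=C=O)(=C=O)(=C=O)(=C=O)=C=O | intermediate
14 | pentacarbonyl{(but-2-en-2-yl)[(6R,10R,14R)-6,10,14,18-tetramethylnonadec-2-yn-6-yloxy]carbene}chromium | CC#CCC[C@](C)(OC(C(C)=CC)=[Cr](=C=O)(=C=O)(=C=O)(=C=O)=C=O)CCC[C@H](C)CCC[C@H](C)CCCC(C)C | intermediate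
15 | α-tocopherol, (2R)-2,5,7,8-tetramethyl-2-[(4R,8R)-4,8,12-trimethyltridecyl]-3,4-dihydro-2H-chromen-6-ol | Cc1c(C)c2O[C@](C)(CCC[C@H](C)CCC[C@H](C)CCCC(C)C)CCc2c(C)c1O | intermediate
16 | 8a-hydroxy-α-tocopherone, (2R)-8a-hydroxy-2,5,7,8-tetramethyl-2-[(4R,8R)-4,8,12-trimethyltridecyl]-2,3,4,8a-tetrahydrochromen-6-one (both epimers at the hemiketal carbon) | CC1=C(C)C2(O)O[C@](C)(CCC[C@H](C)CCC[C@H](C)CCCC(C)C)CCC2=C(C)C1=O | intermediate
17 | tocopherylquinone, 2-[(3R,7R,11R)-3-hydroxy-3,7,11,15-tetramethylhexadecyl]-3,5,6-trimethylcyclohexa-2,5-diene-1,4-dione | CC1=C(C)C(=O)C(CC[C@](C)(O)CCC[C@H](C)CCC[C@H](C)CCCC(C)C)=C(C)C1=O | target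

**Step count and risks**

Total steps: 7. Longest linear sequence: 6 steps (steps 1, 2, 3, 4, 6 and 7; step 5 is the side branch).

Steps most likely to fail:

1. Step 6 (Proposed new method). What may go wrong: addition of the hindered tertiary hydroxyl to the carbene carbon of 13 may be slower than the thermal decay of 13, or the tertiary C–O bond of the product may ionize with loss of the side chain during isolation. The fallback drops the tether and uses the known intermolecular benzannulation; it sets out from 12 and 7 and returns to the route at 17. Acylchromate 12 is O-methylated with Me3OBF4 (CH2Cl2/H2O, 0 °C) to give pentacarbonyl[(but-2-en-2-yl)(methoxy)carbene]chromium F1. Heating F1 with alkynol 7 (THF, 50 °C) should give the two regioisomeric phenols 2-[(3R,7R,11R)-3-hydroxy-3,7,11,15-tetramethylhexadecyl]-4-methoxy-3,5,6-trimethylphenol F2 and 3-[(3R,7R,11R)-3-hydroxy-3,7,11,15-tetramethylhexadecyl]-4-methoxy-2,5,6-trimethylphenol F3, which are not separated. Oxidative demethylation with (NH4)2Ce(NO3)6 in MeCN/H2O should convert both into 17, because exchanging the substituents at C2 and C3 of this quinone gives the same compound.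

2. Step 7 (key step). What may go wrong: on heating, heterolysis or elimination at the tertiary C–O bond of the alkoxycarbene may outrun CO loss, or intermolecular alkyne insertion may compete with the intramolecular one. The fallback moves the side chain from the carbene oxygen to the alkenyl group and uses a symmetric alkyne; it sets out from 7 and returns to the route at 17. Hydrozirconation of 7 with excess Cp2Zr(H)Cl (THF, rt to 40 °C, which should equilibrate the metal to the methyl-bearing alkyne carbon) and iodinolysis with I2 give (2E,6R,10R,14R)-2-iodo-6,10,14,18-tetramethylnonadec-2-en-6-ol F4. Treatment with t-BuLi (3 equiv, −78 °C), Cr(CO)6 (9) and then Me3OBF4 gives pentacarbonyl{[(2E,6R,10R,14R)-6-hydroxy-6,10,14,18-tetramethylnonadec-2-en-2-yl](methoxy)carbene}chromium F5. Dötz benzannulation of F5 with but-2-yne (THF, 50 °C) should give the phenol 2-[(3R,7R,11R)-3-hydroxy-3,7,11,15-tetramethylhexadecyl]-4-methoxy-3,5,6-trimethylphenol F2 as one regioisomer, and (NH4)2Ce(NO3)6 in MeCN/H2O then gives 17. The minor hydrozirconation regioisomer would lead to the same quinone.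

3. Step 4. What may go wrong: Lewis-acid-induced heterolysis of the tertiary C–O bond of the oxetane (elimination to homoallylic alcohols, or attack at the quaternary carbon with loss of configuration) may compete with SN2 opening at the CH2 terminus. The fallback is an acyclic SN2 displacement with the carbinol protected and no Lewis acid; it sets out from 3 and returns to the route at 7. Diol 3 is tosylated at the primary hydroxyl (TsCl, pyridine, 0 °C) to give 4, which is isolated this time. Silylation of the tertiary hydroxyl (Et3SiOTf, 2,6-lutidine, CH2Cl2) gives (3R,7R,11R)-3,7,11,15-tetramethyl-3-(triethylsilyloxy)hexadecyl 4-methylbenzenesulfonate F6. Displacement with MeC≡CLi (6) in THF/DMPU gives triethyl{[(6R,10R,14R)-6,10,14,18-tetramethylnonadec-2-yn-6-yl]oxy}silane F7, and Bu4NF in THF removes the silyl group to give 7.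

Further compounds
F1 | step 6 | pentacarbonyl[(but-2-en-2-yl)(methoxy)carbene]chromium (E/Z mixture) | COC(C(C)=CC)=[Cr](=C=O)(=C=O)(=C=O)(=C=O)=C=O
F2 | step 6 | 2-[(3R,7R,11R)-3-hydroxy-3,7,11,15-tetramethylhexadecyl]-4-methoxy-3,5,6-trimethylphenol | COc1c(C)c(C)c(O)c(CC[C@](C)(O)CCC[C@H](C)CCC[C@H](C)CCCC(C)C)c1C
F3 | step 6 | 3-[(3R,7R,11R)-3-hydroxy-3,7,11,15-tetramethylhexadecyl]-4-methoxy-2,5,6-trimethylphenol | COc1c(C)c(C)c(O)c(C)c1CC[C@](C)(O)CCC[C@H](C)CCC[C@H](C)CCCC(C)C
F4 | step 7 | (2E,6R,10R,14R)-2-iodo-6,10,14,18-tetramethylnonadec-2-en-6-ol | C/C(I)=C\CC[C@](C)(O)CCC[C@H](C)CCC[C@H](C)CCCC(C)C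
F5 | step 7 | pentacarbonyl{[(2E,6R,10R,14R)-6-hydroxy-6,10,14,18-tetramethylnonadec-2-en-2-yl](methoxy)carbene}chromium | COC(/C(C)=C/CC[C@](C)(O)CCC[C@H](C)CCC[C@H](C)CCCC(C)C)=[Cr](=C=O)(=C=O)(=C=O)(=C=O)=C=O
F6 | step 4 | (3R,7R,11R)-3,7,11,15-tetramethyl-3-(triethylsilyloxy)hexadecyl 4-methylbenzenesulfonate | CC[Si](CC)(CC)O[C@@](C)(CCOS(=O)(=O)c1ccc(C)cc1)CCC[C@H](C)CCC[C@H](C)CCCC(C)C
F7 | step 4 | triethyl{[(6R,10R,14R)-6,10,14,18-tetramethylnonadec-2-yn-6-yl]oxy}silane | CC#CCC[C@](C)(O[Si](CC)(CC)CC)CCC[C@H](C)CCC[C@H](C)CCCC(C)C
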